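**Plan**
Retrosynthesis: cut C12–C13 (aldol; succinimide from a cyano acyl oxazolidinone), then C8–C9 and C7–C8 (ring B), then C1–C2 together with C5–C10 (ring A), leaving a chloro dihydropyran acetal and 2-methylbut-1-en-3-yne.
Forward: ring A first by a cationic [4+2]/chloride ring-opening cascade (step 5), then ring B by alkylation at C7, cross-metathesis and a vinyl-radical closure (step 9), then Evans aldol and imide closure (step 12).
Enabling feature: in ring A the C6 carbonyl oxygen lies 1,4 to C2 through C3–C4, so C2=O+–C6=C5 can be held as a cyclic O-vinyl oxocarbenium ion whose termini C2 and C5 take up the C1=C10 alkene. The temporary C2–O–C6 bridge (a 2-oxabicyclo[2.2.2]octane) is then the leaving group for the C2 chloride and gives back the C6 ketone.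
Stereochemistry: C3 from organocatalytic α-chlorination; C2, C5 and C10 relayed from C3 in step 5; C9 from the chair transition state of the radical closure; C12 and C13 from the oxazolidinone auxiliary.

Key step: step 5

Remarks: atom labels C1–C17 are the labdane positions of the target (ring A = C1–C5, C10; ring B = C5–C10; C17 = exocyclic CH2; side chain C11–C16); α/β refer to the usual drawing with the C10 methyl β. Assumption: (2S,5S)-2,5-diphenylpyrrolidine is taken to deliver the 2R α-chloro aldehyde; if the sense is the opposite, its enantiomer is used.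

**Route**

Step 1
Reactants: 1 3,3-dimethyl-5-oxohexanoic acid
Product: 2 4,4,6-trimethyl-3,4-dihydro-2H-pyran-2-one
Conditions: Ac2O, HClO4 (cat.), EtOAc, 25 °C
Reagents that add atoms: none
Why: Acid-catalysed enol lactonisation of a δ-keto acid through its mixed anhydride closes the six-membered enol lactone with the endocyclic C5=C6 double bond, and no stereocentre is formed.

Step 2
Reactants: 2 4,4,6-trimethyl-3,4-dihydro-2H-pyran-2-one
Product: 4 3,3-dimethyl-5-oxohexanal, via lactol 3 (not isolated)
Conditions: DIBAL-H (iBu2AlH, 1.05 equiv), CH2Cl2, −78 °C; aq. potassium sodium tartrate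
Reagents that add atoms: none
Why: Low-temperature half-reduction of the lactone (DIBAL-H lactone-to-lactol reduction) stops at the lactol oxidation level, and the enol hemiacetal set free on work-up opens to the δ-keto aldehyde, which is used without delay.

Step 3
Reactants: 4 3,3-dimethyl-5-oxohexanal
Product: 5 (2R)-2-chloro-3,3-dimethyl-5-oxohexanal
Conditions: NCS, (2S,5S)-2,5-diphenylpyrrolidine (10 mol %), CH2Cl2, 0 °C
Reagents that add atoms: N-chlorosuccinimide O=C1CCC(=O)N1Cl
Why: Enamine-catalysed electrophilic α-chlorination of the aldehyde, in which the hindered C2-symmetric amine condenses only with the aldehyde and shields one enamine face so that chlorine enters to give the R centre (C3 of the target); the configurationally labile product is carried on crude.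

Step 4
Reactants: 5 (2R)-2-chloro-3,3-dimethyl-5-oxohexanal
Product: 7 (3R)-3-chloro-2-methoxy-4,4,6-trimethyl-3,4-dihydro-2H-pyran, via hemiacetal 6 (not isolated)
Conditions: MeOH (3 equiv), PPTS (cat.), 4 Å MS, CH2Cl2, 25 °C
Reagents that add atoms: methanol CO
Why: Acid-catalysed cyclo-acetalisation of a 1,5-keto aldehyde, in which the hemiacetal hydroxyl adds to the ketone and the tertiary hemiketal dehydrates towards C5, should give the cyclic enol acetal as a mixture of C2 epimers (both ionise to the same cation in step 5) without touching the C3 chlorine centre.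

Step 5
Reactants: 7 (3R)-3-chloro-2-methoxy-4,4,6-trimethyl-3,4-dihydro-2H-pyran; 8 2-methylbut-1-en-3-yne
Product: 11 1-[(1R,3R,4R,6S)-3,4-dichloro-6-ethynyl-2,2,6-trimethylcyclohexyl]ethan-1-one, via oxocarbenium ion 9 (not isolated), via bridged oxocarbenium ion 10 (not isolated)
Conditions: TiCl4 (1.5 equiv), 8 (5 equiv), CH2Cl2, −78 to −20 °C (7 added slowly); aq. NaHCO3
Reagents that add atoms: titanium tetrachloride Cl[Ti](Cl)(Cl)Cl
Why: Proposed new method: TiCl4 ionises the acetal to the cyclic O-vinyl oxocarbenium ion 9, a cationic 2-oxadiene (C2=O+–C6=C5) whose termini C2 and C5 are tied 1,4 by C3–C4; the CH2 end of 8 attacks C2 (Markovnikov), the tertiary propargylic cation at C10 is trapped by the enol ether carbon C5, and the resulting 2-oxoniabicyclo[2.2.2]octene 10 is dealkylated at C2 by chloride from the chlorotitanate (SN2), which returns the C6 ketone and installs the C2 chloride. The closest known reaction types are the oxa-Povarov and 2-benzopyrylium [4+2] reactions of O-aryl or O-vinyl oxocarbenium ions with alkenes, the chloride-terminated Prins cyclisation, and the halide dealkylation of alkoxycarbenium ions. Ring A (C1–C2–C3–C4–C5–C10) closes by 6-exo attack of the C5=C6 enol ether on the C10 cation through a boat, the same bond completing the temporary 2-oxabicyclo[2.2.2]octane, which the chloride then opens so that only the carbocycle remains. C2 is controlled by C3: the enyne adds to the face of 9 anti to the chlorine, so the bridging oxygen is syn to it and backside displacement gives the trans-diequatorial 2,3-dichloride; C5 is fixed by the suprafacial bridge (acetyl cis to the C3 chlorine, also the thermodynamic epimer); at C10 the planar cation turns its smallest group, the ethynyl, into the slot next to the C4 methyl of the C3–C4 bridge and its methyl towards the open O=C6 bridge. The step needs the cross-reaction to outrun self-condensation and proton loss of 9 (hindered neopentyl enol ether, excess 8, slow addition of 7 to TiCl4 and 8) and needs C–O cleavage at C2 to outrun aqueous quench (non-basic chloride medium, warming to −20 °C before work-up).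

Step 6
Reactants: 11 1-[(1R,3R,4R,6S)-3,4-dichloro-6-ethynyl-2,2,6-trimethylcyclohexyl]ethan-1-one
Product: 12 1-[(1R,3R,4R,6R)-3,4-dichloro-6-ethenyl-2,2,6-trimethylcyclohexyl]ethan-1-one
Conditions: H2 (1 atm), Lindlar catalyst (Pd/CaCO3 poisoned with Pb(OAc)2), quinoline, EtOAc, 25 °C
Reagents that add atoms: none
Why: Lindlar semi-hydrogenation of the terminal alkyne stops at the vinyl group on the poisoned palladium surface and leaves the ketone and the secondary chlorides untouched; no stereocentre is formed.

Step 7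
Reactants: 12 1-[(1R,3R,4R,6R)-3,4-dichloro-6-ethenyl-2,2,6-trimethylcyclohexyl]ethan-1-one; 13 2,3-dibromoprop-1-ene
Product: 15 4-bromo-1-[(1R,3R,4R,6R)-3,4-dichloro-6-ethenyl-2,2,6-trimethylcyclohexyl]pent-4-en-1-one, via lithium enolate 14 (not isolated)
Conditions: LDA (LiN(iPr)2, 1.05 equiv), THF, −78 °C; then 13, DMPU, −78 to −20 °C
Reagents that add atoms: none
Why: Kinetic enolate alkylation, since LDA removes a proton from the methyl group (C7) and not from the neopentyl methine C5, and the terminal enolate displaces the allylic bromide faster than any elimination at the secondary chlorides; no stereocentre is formed.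

Step 8
Reactants: 15 4-bromo-1-[(1R,3R,4R,6R)-3,4-dichloro-6-ethenyl-2,2,6-trimethylcyclohexyl]pent-4-en-1-one; 16 (E)-but-2-enal
Product: 17 (2E)-3-[(1R,2R,4R,5R)-2-(4-bromopent-4-enoyl)-4,5-dichloro-1,3,3-trimethylcyclohexyl]prop-2-enal
Conditions: second-generation Hoveyda–Grubbs catalyst RuCl2(H2IMes)(=CH-C6H4-2-OiPr) (10 mol %), 16 (10 equiv), CH2Cl2, 40 °C
Reagents that add atoms: none
Why: Olefin cross-metathesis of the monosubstituted vinyl group with the enal partner should give the conjugated E-enal under thermodynamic control, while the 2-bromo-1,1-disubstituted alkene does not engage the ruthenium carbene.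

Step 9
Reactants: 17 (2E)-3-[(1R,2R,4R,5R)-2-(4-bromopent-4-enoyl)-4,5-dichloro-1,3,3-trimethylcyclohexyl]prop-2-enal
Product: 18 2-[(1S,4aR,6R,7R,8aR)-6,7-dichloro-5,5,8a-trimethyl-2-methylidene-4-oxodecahydronaphthalen-1-yl]acetaldehyde
Conditions: Bu3SnH (1.3 equiv, syringe pump), AIBN (cat.), PhH, 80 °C
Reagents that add atoms: none
Why: Vinyl radical 6-exo-trig cyclisation onto the enal β-carbon (tin hydride radical chain) closes ring B between the two equatorial arms at C5 and C10 (trans fusion), leaves the C8 exocyclic methylene, and sets C9 through a chair transition state in which the E-enal arm is equatorial to avoid allylic strain with the C10 substituents, so that H-9 is axial (α) before the α-formyl radical is reduced to the aldehyde.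

Step 10
Reactants: 19 (4R)-4-benzyl-1,3-oxazolidin-2-one; 20 3-cyanopropanoic acid
Product: 21 4-[(4R)-4-benzyl-2-oxo-1,3-oxazolidin-3-yl]-4-oxobutanenitrile
Conditions: 20, PivCl, Et3N, THF, −20 °C; then 19, LiCl, 25 °C
Reagents that add atoms: none
Why: N-Acylation of the oxazolidinone by the mixed pivalic anhydride of the acid (LiCl/Et3N method) gives the aldol donor; its only stereocentre comes from the auxiliary.

Step 11
Reactants: 18 2-[(1S,4aR,6R,7R,8aR)-6,7-dichloro-5,5,8a-trimethyl-2-methylidene-4-oxodecahydronaphthalen-1-yl]acetaldehyde; 21 4-[(4R)-4-benzyl-2-oxo-1,3-oxazolidin-3-yl]-4-oxobutanenitrile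
Product: 23 (3R,4S)-3-[(4R)-4-benzyl-2-oxo-1,3-oxazolidine-3-carbonyl]-5-[(1S,4aR,6R,7R,8aR)-6,7-dichloro-5,5,8a-trimethyl-2-methylidene-4-oxodecahydronaphthalen-1-yl]-4-hydroxypentanenitrile, via boron enolate 22 (not isolated)
Conditions: 21, Bu2BOTf, iPr2NEt, CH2Cl2, −78 to 0 °C; then 18, −78 to 0 °C; pH 7 buffer, MeOH, H2O2
Reagents that add atoms: none
Why: Evans syn-aldol reaction, in which the Z-boron enolate of the imide (the nitrile α-position is not enolised) adds to the aldehyde through a closed chair transition state on the face away from the benzyl group, so that the (R)-auxiliary sets C13 as R and C12 as S under reagent control while the hindered C6 ketone stays out.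

Step 12
Reactants: 23 (3R,4S)-3-[(4R)-4-benzyl-2-oxo-1,3-oxazolidine-3-carbonyl]-5-[(1S,4aR,6R,7R,8aR)-6,7-dichloro-5,5,8a-trimethyl-2-methylidene-4-oxodecahydronaphthalen-1-yl]-4-hydroxypentanenitrile
Product: 25 haterumaimide B, via primary amide 24 (not isolated)
Conditions: [PtH(PMe2OH)(PMe2O)2H] (5 mol %), EtOH/H2O (4:1), 80 °C
Reagents that add atoms: water O
Why: Neutral platinum-catalysed nitrile hydration gives the primary amide, whose nitrogen then acylates at the activated N-acyl oxazolidinone carbonyl (5-exo-trig imide formation with release of the auxiliary), so the succinimide closes without base and C12, C13 and the β,γ-unsaturated ketone are not disturbed.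

**Compound list**
1 | 3,3-dimethyl-5-oxohexanoic acid | CC(=O)CC(C)(C)CC(=O)O | starting material
2 | 4,4,6-trimethyl-3,4-dihydro-2H-pyran-2-one | CC1=CC(C)(C)CC(=O)O1 | intermediate
3 | 4,4,6-trimethyl-3,4-dihydro-2H-pyran-2-ol (lactol) | CC1=CC(C)(C)CC(O)O1 | intermediate (not isolated)
4 | 3,3-dimethyl-5-oxohexanal | CC(=O)CC(C)(C)CC=O | intermediate
5 | (2R)-2-chloro-3,3-dimethyl-5-oxohexanal | CC(=O)CC(C)(C)[C@@H](Cl)C=O | intermediate
6 | (5R)-5-chloro-6-hydroxy-6-methoxy-4,4-dimethylhexan-2-one (hemiacetal, both C6 epimers) | CC(=O)CC(C)(C)[C@@H](Cl)C(O)OC | intermediate (not isolated)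
7 | (3R)-3-chloro-2-methoxy-4,4,6-trimethyl-3,4-dihydro-2H-pyran (both C2 epimers) | COC1OC(C)=CC(C)(C)[C@H]1Cl | intermediate
8 | 2-methylbut-1-en-3-yne | C=C(C)C#C | starting material
9 | (3R)-3-chloro-4,4,6-trimethyl-3,4-dihydropyrylium (cyclic O-vinyl oxocarbenium ion) | CC1=CC(C)(C)[C@@H](Cl)C=[O+]1 | intermediate (not isolated)
10 | (1S,4R,5S,7R)-7-chloro-5-ethynyl-3,5,8,8-tetramethyl-2-oxabicyclo[2.2.2]oct-2-en-2-ium (C7–Cl and 5-methyl syn to the O2=C3 bridge) | CC1=[O+][C@H]2C[C@](C)(C#C)[C@@H]1C(C)(C)[C@H]2Cl | intermediate (not isolated)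
11 | 1-[(1R,3R,4R,6S)-3,4-dichloro-6-ethynyl-2,2,6-trimethylcyclohexyl]ethan-1-one | CC(=O)[C@H]1C(C)(C)[C@@H](Cl)[C@H](Cl)C[C@]1(C)C#C | intermediate
12 | 1-[(1R,3R,4R,6R)-3,4-dichloro-6-ethenyl-2,2,6-trimethylcyclohexyl]ethan-1-one | CC(=O)[C@H]1C(C)(C)[C@@H](Cl)[C@H](Cl)C[C@]1(C)C=C | intermediate
13 | 2,3-dibromoprop-1-ene | C=C(Br)CBr | starting material
14 | lithium 1-[(1R,3R,4R,6R)-3,4-dichloro-6-ethenyl-2,2,6-trimethylcyclohexyl]ethenolate (terminal enolate of 12) | [Li]OC(=C)[C@H]1C(C)(C)[C@@H](Cl)[C@H](Cl)C[C@]1(C)C=C | intermediate (not isolated)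
15 | 4-bromo-1-[(1R,3R,4R,6R)-3,4-dichloro-6-ethenyl-2,2,6-trimethylcyclohexyl]pent-4-en-1-one | C=C(Br)CC(=O)[C@H]1C(C)(C)[C@@H](Cl)[C@H](Cl)C[C@]1(C)C=C | intermediate
16 | (E)-but-2-enal | C/C=C/C=O | starting material
17 | (2E)-3-[(1R,2R,4R,5R)-2-(4-bromopent-4-enoyl)-4,5-dichloro-1,3,3-trimethylcyclohexyl]prop-2-enal | C=C(Br)CC(=O)[C@H]1C(C)(C)[C@@H](Cl)[C@H](Cl)C[C@]1(C)/C=C/C=O | intermediate
18 | 2-[(1S,4aR,6R,7R,8aR)-6,7-dichloro-5,5,8a-trimethyl-2-methylidene-4-oxodecahydronaphthalen-1-yl]acetaldehyde | C=C1CC(=O)[C@H]2C(C)(C)[C@@H](Cl)[C@H](Cl)C[C@]2(C)[C@H]1CC=O | intermediate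
19 | (4R)-4-benzyl-1,3-oxazolidin-2-one | O=C1N[C@H](Cc2ccccc2)CO1 | starting material
20 | 3-cyanopropanoic acid | N#CCCC(=O)O | starting material
21 | 4-[(4R)-4-benzyl-2-oxo-1,3-oxazolidin-3-yl]-4-oxobutanenitrile | N#CCCC(=O)N1[C@H](Cc2ccccc2)COC1=O | intermediate
22 | (Z)-dibutylboron enolate of 21 | CCCCB(CCCC)O/C(=C\CC#N)N1[C@H](Cc2ccccc2)COC1=O | intermediate (not isolated)
23 | (3R,4S)-3-[(4R)-4-benzyl-2-oxo-1,3-oxazolidine-3-carbonyl]-5-[(1S,4aR,6R,7R,8aR)-6,7-dichloro-5,5,8a-trimethyl-2-methylidene-4-oxodecahydronaphthalen-1-yl]-4-hydroxypentanenitrile | C=C1CC(=O)[C@H]2C(C)(C)[C@@H](Cl)[C@H](Cl)C[C@]2(C)[C@H]1C[C@H](O)[C@@H](CC#N)C(=O)N1[C@H](Cc2ccccc2)COC1=O | intermediate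
24 | (3R,4S)-3-[(4R)-4-benzyl-2-oxo-1,3-oxazolidine-3-carbonyl]-5-[(1S,4aR,6R,7R,8aR)-6,7-dichloro-5,5,8a-trimethyl-2-methylidene-4-oxodecahydronaphthalen-1-yl]-4-hydroxypentanamide | C=C1CC(=O)[C@H]2C(C)(C)[C@@H](Cl)[C@H](Cl)C[C@]2(C)[C@H]1C[C@H](O)[C@@H](CC(N)=O)C(=O)N1[C@H](Cc2ccccc2)COC1=O | intermediate (not isolated)
25 | haterumaimide B, (3R)-3-[(1S)-2-[(1S,4aR,6R,7R,8aR)-6,7-dichloro-5,5,8a-trimethyl-2-methylidene-4-oxodecahydronaphthalen-1-yl]-1-hydroxyethyl]pyrrolidine-2,5-dione | C=C1CC(=O)[C@H]2C(C)(C)[C@@H](Cl)[C@H](Cl)C[C@]2(C)[C@H]1C[C@H](O)[C@H]1CC(=O)NC1=O | target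

**Step count**
Total: 12 steps. Longest linear sequence: 11 steps (steps 1–9, 11, 12).

**Steps most likely to fail**

Step 5 (key step). The ionised acetal may be used up by self-condensation or proton loss before it meets the weakly nucleophilic enyne. The C10 cation may be quenched by chloride before ring closure, the face selection at C10 may be low, and the bridged ion may be hydrolysed instead of being opened by chloride. The fallback builds ring A stepwise by known reactions; it sets out from 5 and comes back at 11. Indium-mediated Barbier addition of 13 to the aldehyde (In, THF/H2O) should give, by dipole-controlled addition anti to the chlorine, (5R,6S)-8-bromo-5-chloro-6-hydroxy-4,4-dimethylnon-8-en-2-one F1. Appel-type chlorination (Ph3P, NCS, CH2Cl2) with inversion should give (5R,6R)-8-bromo-5,6-dichloro-4,4-dimethylnon-8-en-2-one F2. Negishi coupling of the vinyl bromide with ethynylzinc bromide (Pd(PPh3)4, THF) gives (5R,6R)-5,6-dichloro-4,4-dimethyl-8-methylidenedec-9-yn-2-one F3, and Co2(CO)8 in CH2Cl2 gives the hexacarbonyldicobalt complex of F3 F4. HBF4·OEt2 protonates the complexed enyne to the tertiary cobalt-stabilised propargylic cation, which alkylates the ketone enol at C5 (intramolecular Nicholas reaction) through a chair with the dichloride equatorial, the cobalt cluster equatorial and the C10 methyl axial, to give the hexacarbonyldicobalt complex of 11 F5. Oxidative decomplexation with (NH4)2Ce(NO3)6 in acetone returns to 11.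

Step 8. Cross-metathesis at a vinyl group on a quaternary carbon may be slow or stall, with catalyst decomposition and self-metathesis of the partner taking over. The fallback sets out from 15 and comes back at 17. Lemieux–Johnson cleavage (OsO4 cat., NaIO4, 2,6-lutidine, dioxane/H2O), which should attack the vinyl group in preference to the electron-poor bromoalkene, gives (1S,2R,4R,5R)-2-(4-bromopent-4-enoyl)-4,5-dichloro-1,3,3-trimethylcyclohexane-1-carbaldehyde F6. Wittig olefination with Ph3P=CHCHO (PhMe, 80 °C) then gives the E-enal 17.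

Step 9. The vinyl radical may be reduced before it cyclises or close in the 7-endo mode, the stannyl radical may add to the enal, and the face selection at C9 may be poor. The fallback sets out from 17 and comes back at 18 with no new compound. A palladium-mediated reductive Heck cyclisation (Pd(OAc)2, PPh3, HCO2Na, Bu4NCl, DMF, 80 °C) forms the same C8–C9 bond by syn-carbopalladation of the enal followed by protonation of the palladium enolate.

**Further compounds**
F1 | step 5 | (5R,6S)-8-bromo-5-chloro-6-hydroxy-4,4-dimethylnon-8-en-2-one | CC(=O)CC(C)(C)[C@@H](Cl)[C@@H](O)CC(Br)=C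
F2 | step 5 | (5R,6R)-8-bromo-5,6-dichloro-4,4-dimethylnon-8-en-2-one | CC(=O)CC(C)(C)[C@@H](Cl)[C@H](Cl)CC(Br)=C
F3 | step 5 | (5R,6R)-5,6-dichloro-4,4-dimethyl-8-methylidenedec-9-yn-2-one | CC(=O)CC(C)(C)[C@@H](Cl)[C@H](Cl)CC(=C)C#C
F4 | step 5 | hexacarbonyldicobalt complex of F3 | CC(=O)CC(C)(C)[C@@H](Cl)[C@H](Cl)CC(=C)C12[CH]3[Co]1(=C=O)(=C=O)(=C=O)[Co]23(=C=O)(=C=O)=C=O
F5 | step 5 | hexacarbonyldicobalt complex of 11 | CC(=O)[C@H]1C(C)(C)[C@@H](Cl)[C@H](Cl)C[C@]1(C)C23[CH]4[Co]2(=C=O)(=C=O)(=C=O)[Co]34(=C=O)(=C=O)=C=O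
F6 | step 8 | (1S,2R,4R,5R)-2-(4-bromopent-4-enoyl)-4,5-dichloro-1,3,3-trimethylcyclohexane-1-carbaldehyde | C=C(Br)CC(=O)[C@H]1C(C)(C)[C@@H](Cl)[C@H](Cl)C[C@]1(C)C=O
F0 | step 9 | none | none
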